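## Analysis of the target

Target 17 is a biflavonoid. C3 of a 5,7-dihydroxy-2-(4-hydroxyphenyl)chroman-4-one (flavanone rings A and C) is bonded to C3' of a 5,7,4'-trihydroxyflavone, so ring B of the flavone is a phenol that carries the flavanone on the carbon next to its hydroxyl. The only stereocentres are C2 (R) and C3 (S) of flavanone ring C; they are adjacent, and the two aryl groups are trans and both equatorial on the half-chair. C3–H is benzylic and alpha to the C4 ketone, so it exchanges easily, but the trans arrangement is the stable one. C2 is lost only by ring opening (retro-oxa-Michael) under base, so the absolute configuration rests on C2 and on keeping base away once the ketone is present. The other functions are six phenols, two of them chelated to the C4 carbonyl groups, and a flavone enone that can be reduced. The difficulty is the crowded C3–C3' bond, which joins a carbon flanked by a ketone and a benzylic ether carbon to an arene carbon ortho to oxygen, together with absolute control at C2 in a class of compounds that racemises readily. The strategy rests on ring C: the array O1–C2–C3–C4 with trans aryl groups on C2 and C3 corresponds to an ortho-quinone methide (C4, C4a, C8a, O1) and an E-1,2-diarylethene (C2, C3).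

## Retrosynthetic reasoning

17 from 16. All six phenols are masked in 16 as groups that leave under hydrogenolysis: five benzyl ethers and one benzyl carbonate. One neutral final step then frees the target without exposing the flavanone to base.

16 from 15 from 14. The C4 ketone is traced back to the secondary benzylic alcohol 15 and further to the methyl ether 14. The ring-forming step delivers C4 one oxidation step below the ketone, so only an ether-to-hydroxyl exchange and one oxidation are needed. The configuration at C4 is irrelevant because the centre disappears.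

14 from 13 and 11. The bonds C3–C4 and O1–C2 are cut. Both lie in ring C between the two halves, so this cut divides the molecule into two fragments of similar size and converts the trans relationship at C2/C3 into the E geometry of stilbene 11. The four-atom partner is the methoxy ortho-quinone methide 13, which forms in the flask from acetal 12 and thus from aldehyde 2. The forward reaction has to control which alkene carbon bonds to C4, add to one face of 13 under a chiral Brønsted acid, and keep the alkene geometry.

11 from 10. The carbonate on the ring B oxygen is installed last, because it would not survive the base and heat of the earlier steps. Its role is electronic: it lowers the donor strength of that oxygen so that the other aryl ring alone directs the cycloaddition.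

10 from 7 and 9. The bond between C3' of ring B and the alkene carbon is cut, which is a Heck disconnection between aryl bromide 7 and styrene 9 and gives the E alkene directly. The alkene is introduced after the flavone is complete because it would not survive the oxidative ring closure. Styrene 9 comes from aldehyde 8 by methylenation.

7 from 6 from 4 and 5. The flavone pyranone ring is opened at O1–C2 to the 2'-hydroxychalcone 6, which is cut at its alkene into methyl ketone 4 and aldehyde 5 (aldol condensation). The bromine of 5 is the handle for the later coupling.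

4 from 3, and 2 from 1. Both ring A building blocks come from the corresponding trihydroxy carbonyl compounds by double O-benzylation that spares the chelated ortho hydroxyl. That hydroxyl is the one needed later as the ring oxygen.

## Alternatives that were turned down

Alternative 1: Flavone ring B, the phenol ring that links the halves, is cut at C2'–C3' and C1'–C6' into pyranone A2 and ethynylchromone A3. On heating, the two undergo a (4+2) cycloaddition, the bridged lactone adduct decarboxylates, and the arene of deoxybenzoin A1 results.
- For it: the orientation is electronically matched (the alkoxy group on the diene and the acceptor on the alkyne place the chromone para to oxygen), there is no stereochemistry to control, and the crowded ring is made without a cross-coupling.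
- Against it: ring B is an ordinary phenol ring that is bought in 5, so building it costs steps; A2 and A3 are not commercial and each needs several steps; pyranones are sluggish dienes that need high temperature, at which an alkynyl chromone tends to polymerise.
- Decisive point: A1 has no stereocentre. C2 and C3 would still have to be made by condensation with aldehyde 8 and an enantioselective ring closure, which is the problem of Alternative 3.
- Comparison: Alternative 1 is stronger on the certainty of regiochemistry in its key step and on precedent for the reaction type. The chosen strategy makes ring C and all stereocentres in its key step and needs only short precursor syntheses.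

Alternative 2: Flavone ring A is cut at C4a–C5, C5–C6, C7–C8 and C8–C8a into diazo ketone A5 and siloxyalkyne A6. Wolff rearrangement of A5 gives a pyranonyl ketene, which adds to A6; the cyclobutenone opens and the dienylketene closes by six-electron electrocyclisation to the phenol A4.
- For it: the cascade makes four bonds with fixed regiochemistry and delivers the 5-hydroxyl and the 7-oxygen differentiated.
- Against it: ring A is also a ring that is bought (in 3), and differentiated 5- and 7-oxygens have no value for a target with all phenols free. A5 needs a hazardous diazo homologation at the end of a long sequence, and the photochemical step must be run on chromones that absorb strongly.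
- Decisive point: A4 still lacks the flavanone stereocentres. An aryl group would have to be added enantioselectively to C2 of a 3-arylchromone, a hindered and poor acceptor.
- Comparison: Alternative 2 is the more original way to a flavone, but it spends its key step on the easy half. The chosen strategy buys ring A twice and spends its key step on ring C, where the difficulty lies.

Alternative 3: Ring C is cut only at O1–C2, which leads to the alpha-aryl-2'-hydroxychalcone A8, made from A1 and aldehyde 8. A bifunctional cinchona thiourea catalyst would deprotonate the phenol and activate the enone, the oxygen adds to the beta carbon, and C3 equilibrates to trans to give hexabenzyl ether A7.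
- For it: A7 is at the right oxidation level and one hydrogenolysis from the target, there is no regiochemical question, and asymmetric oxa-Michael closure to flavanones is a known reaction class. On end-game economy and precedent this alternative is stronger than the chosen one.
- Against it: the known asymmetric closures rely on an activating ester at the alpha carbon, whereas an alpha-aryl group twists and deactivates the enone, and the doubly ortho-oxygenated aryl ketone is out of plane as well. The basic catalyst that equilibrates C3 also opens the ring again, so the configuration at C2 rests on kinetic control in a reversible reaction.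
- Against it on step economy: A8 requires a long linear sequence, because its deoxybenzoin must carry the whole flavone.
- Comparison: the chosen strategy sets C2 and C3 together under acid, where the ring does not reopen, and joins two fragments late. It pays with three steps of adjustment after the key step and a key step without direct precedent.

Key step: step 8

Remarks on the chemistry:
- The sense of induction of the phosphoric acid in step 8 cannot be read from the structures; the (R)-acid is written, and its enantiomer is used instead if it favours the mirror-image series.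
- Compounds 14 and 15 are written as the C4 epimers with all three ring C substituents equatorial; the other C4 epimer, if formed, is carried along because C4 becomes a carbonyl carbon in step 10.

## Route

Step 1
Reactants: 1 2,4,6-trihydroxybenzaldehyde
Product: 2 2-hydroxy-4,6-bis(benzyloxy)benzaldehyde
Conditions: BnBr (2.05 equiv), K2CO3 (2.2 equiv), DMF, 0 °C → rt
Reagents that add atoms: benzyl bromide, BrCc1ccccc1
Why: Williamson ether synthesis; the 4-hydroxyl is the most acidic and one ortho hydroxyl follows, while the remaining ortho hydroxyl is held in a hydrogen bond to the aldehyde oxygen and is the poorest nucleophile, so alkylation should stop at the bis-ether.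

Step 2
Reactants: 3 1-(2,4,6-trihydroxyphenyl)ethan-1-one
Product: 4 1-[2-hydroxy-4,6-bis(benzyloxy)phenyl]ethan-1-one
Conditions: BnBr (2.1 equiv), K2CO3 (2.2 equiv), DMF, rt
Reagents that add atoms: benzyl bromide, BrCc1ccccc1
Why: Williamson ether synthesis under the same chelation control as in step 1; the hydroxyl bonded to the ketone oxygen stays free and later becomes the ring oxygen of the flavone.

Step 3
Reactants: 4 1-[2-hydroxy-4,6-bis(benzyloxy)phenyl]ethan-1-one; 5 3-bromo-4-hydroxybenzaldehyde
Product: 6 (2E)-3-(3-bromo-4-hydroxyphenyl)-1-[2-hydroxy-4,6-bis(benzyloxy)phenyl]prop-2-en-1-one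
Conditions: KOH (50% aq, excess), EtOH, rt → 40 °C; then dilute HCl
Reagents that add atoms: none
Why: Claisen-Schmidt (crossed aldol) condensation; the methyl ketone enolate adds to the aldehyde and the aldol loses water to the conjugated E enone. The ortho bromine weakens the donor effect of the phenoxide of 5, so the aldehyde should stay electrophilic enough, and both phenols are carried as phenoxides without protection.

Step 4
Reactants: 6 (2E)-3-(3-bromo-4-hydroxyphenyl)-1-[2-hydroxy-4,6-bis(benzyloxy)phenyl]prop-2-en-1-one
Product: 7 5,7-bis(benzyloxy)-2-(3-bromo-4-hydroxyphenyl)-4H-chromen-4-one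
Conditions: I2 (10 mol%), DMSO, 130 °C
Reagents that add atoms: none
Why: Iodine-mediated oxidative cyclisation of a 2'-hydroxychalcone; the phenol adds to the enone and the new ring is dehydrogenated, with DMSO returning HI to I2 so that a catalytic amount suffices. Benzyl ethers and the aryl bromide are inert, and the small amount of I2 limits ring iodination.

Step 5
Reactants: 8 4-benzyloxybenzaldehyde
Product: 9 1-(benzyloxy)-4-ethenylbenzene (4-benzyloxystyrene)
Conditions: Ph3PCH3Br, KOtBu, THF, 0 °C → rt
Reagents that add atoms: methyltriphenylphosphonium bromide, C[P+](c1ccccc1)(c1ccccc1)c1ccccc1.[Br-]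
Why: Wittig methylenation of an aromatic aldehyde with the unstabilised ylide; no other reactive group is present.

Step 6
Reactants: 7 5,7-bis(benzyloxy)-2-(3-bromo-4-hydroxyphenyl)-4H-chromen-4-one; 9 1-(benzyloxy)-4-ethenylbenzene
Product: 10 5,7-bis(benzyloxy)-2-{3-[(E)-2-(4-benzyloxyphenyl)ethenyl]-4-hydroxyphenyl}-4H-chromen-4-one
Conditions: Pd(OAc)2 (5 mol%), P(o-tol)3 (10 mol%), Et3N, DMF, 100 °C
Reagents that add atoms: none
Why: Heck reaction; oxidative addition of the aryl bromide to zerovalent palladium, syn insertion of the styrene at its terminal carbon and syn beta-hydride elimination give the E alkene. The bulky triarylphosphine is the ligand suited to aryl bromides that carry a free hydroxyl.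

Step 7
Reactants: 10 5,7-bis(benzyloxy)-2-{3-[(E)-2-(4-benzyloxyphenyl)ethenyl]-4-hydroxyphenyl}-4H-chromen-4-one
Product: 11 benzyl 2-[(E)-2-(4-benzyloxyphenyl)ethenyl]-4-[5,7-bis(benzyloxy)-4-oxo-4H-chromen-2-yl]phenyl carbonate
Conditions: BnOCOCl, pyridine, CH2Cl2, 0 °C
Reagents that add atoms: benzyl chloroformate, O=C(Cl)OCc1ccccc1
Why: Acylation of the only free phenol with a chloroformate. The carbonate lowers the donor strength of the ring B oxygen, keeps that phenol from adding to the alkene under acid, and leaves together with the benzyl ethers in the last step.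

Step 8
Reactants: 2 2-hydroxy-4,6-bis(benzyloxy)benzaldehyde; 11 benzyl 2-[(E)-2-(4-benzyloxyphenyl)ethenyl]-4-[5,7-bis(benzyloxy)-4-oxo-4H-chromen-2-yl]phenyl carbonate
Product: 14 benzyl 2-[(2R,3R,4R)-5,7-bis(benzyloxy)-2-(4-benzyloxyphenyl)-4-methoxy-3,4-dihydro-2H-chromen-3-yl]-4-[5,7-bis(benzyloxy)-4-oxo-4H-chromen-2-yl]phenyl carbonate, via dimethyl acetal 12 (not isolated), via methoxy ortho-quinone methide 13 (not isolated)
Conditions: 2 (1.3 equiv), HC(OMe)3 (3 equiv), (R)-3,3'-bis(2,4,6-triisopropylphenyl)-1,1'-binaphthalene-2,2'-diyl hydrogen phosphate (10 mol%), molecular sieves 5 Å, CH2Cl2, −20 °C → rt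
Reagents that add atoms: trimethyl orthoformate, COC(OC)OC
Why: Proposed new method: the acid turns 2 into acetal 12 and, by loss of methanol, into the methoxy ortho-quinone methide 13, which reacts as an oxocarbenium ion hydrogen-bonded through its phenolic oxygen to the chiral phosphate; C4 of 13 bonds to the alkene carbon of 11 that carries ring B of the flavone, positive charge builds on the carbon next to the 4-benzyloxyphenyl ring, and the phenolic oxygen closes onto it on the same face, an asynchronous inverse-electron-demand hetero-Diels-Alder reaction. The closest known reaction type is the acid-catalysed (4+2) cycloaddition of ortho-quinone methides from salicylaldehyde acetals with styrenes to 4-alkoxyflavans, which has chiral phosphoric acid versions but none with a 1,2-diarylethene. Ring C closes by (4+2) cycloaddition of the four-atom unit C4-C4a-C8a-O1 onto the two alkene carbons; in the stepwise limit this is a 6-endo-trig attack of oxygen on the benzylic cation. C2 and C3 take their trans relationship from suprafacial addition to the E alkene (a short-lived cation would close to the same diequatorial product) and their absolute configuration from the face of 13 that the phosphate leaves open. C4 follows from the endo position of the C2 aryl group over E-configured 13 and is of no consequence, because it becomes a ketone. The step needs regioselectivity, which rests on the para-alkoxy donor of one ring against the carbonate and the chromone on the other, and chemoselectivity for the alkene over Friedel-Crafts attack on the alkoxy arenes, which the weak acid and the low temperature should favour.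

Step 9
Reactants: 14 benzyl 2-[(2R,3R,4R)-5,7-bis(benzyloxy)-2-(4-benzyloxyphenyl)-4-methoxy-3,4-dihydro-2H-chromen-3-yl]-4-[5,7-bis(benzyloxy)-4-oxo-4H-chromen-2-yl]phenyl carbonate
Product: 15 benzyl 2-[(2R,3R,4R)-5,7-bis(benzyloxy)-2-(4-benzyloxyphenyl)-4-hydroxy-3,4-dihydro-2H-chromen-3-yl]-4-[5,7-bis(benzyloxy)-4-oxo-4H-chromen-2-yl]phenyl carbonate
Conditions: HCl (0.1 M), THF/H2O 4:1, 0 °C → rt; NaHCO3 quench
Reagents that add atoms: water, O
Why: SN1 solvolysis of a benzylic ether; C4 ionises easily because the 5,7-dioxygenated ring stabilises the cation, and water in large excess takes the place of methanol, entering anti to the C3 aryl group. Dilute acid and low temperature are chosen to suppress loss of the C3 proton from the cation; C2 and C3 are not touched.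

Step 10
Reactants: 15 benzyl 2-[(2R,3R,4R)-5,7-bis(benzyloxy)-2-(4-benzyloxyphenyl)-4-hydroxy-3,4-dihydro-2H-chromen-3-yl]-4-[5,7-bis(benzyloxy)-4-oxo-4H-chromen-2-yl]phenyl carbonate
Product: 16 benzyl 2-[(2R,3S)-5,7-bis(benzyloxy)-2-(4-benzyloxyphenyl)-4-oxo-3,4-dihydro-2H-chromen-3-yl]-4-[5,7-bis(benzyloxy)-4-oxo-4H-chromen-2-yl]phenyl carbonate
Conditions: 2-iodoxybenzoic acid (1.5 equiv), DMSO/THF 2:1, rt
Reagents that add atoms: none
Why: Oxidation of a secondary benzylic alcohol by the hypervalent iodine reagent through ligand exchange and removal of the alpha hydrogen; at room temperature the reagent should not dehydrogenate the ketone. Both C4 epimers converge, the trans arrangement at C3 is the stable one next to the new ketone, and the descriptor at C3 changes from R to S only because the priorities change.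

Step 11
Reactants: 16 benzyl 2-[(2R,3S)-5,7-bis(benzyloxy)-2-(4-benzyloxyphenyl)-4-oxo-3,4-dihydro-2H-chromen-3-yl]-4-[5,7-bis(benzyloxy)-4-oxo-4H-chromen-2-yl]phenyl carbonate
Product: 17 (2R,3S)-3-[5-(5,7-dihydroxy-4-oxo-4H-chromen-2-yl)-2-hydroxyphenyl]-5,7-dihydroxy-2-(4-hydroxyphenyl)-2,3-dihydro-4H-chromen-4-one
Conditions: H2 (1 atm), Pd/C (10 wt%), THF/MeOH 1:1, rt
Reagents that add atoms: none
Why: Hydrogenolysis of five benzyl ethers and of the benzyl carbonate, whose carbonic half-ester loses CO2. Neutral conditions keep ring C closed, and the flavone double bond and the chelated ketones are reduced more slowly than O-benzyl bonds are cleaved.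

## Compound list

1 | 2,4,6-trihydroxybenzaldehyde | O=Cc1c(O)cc(O)cc1O | starting material
2 | 2-hydroxy-4,6-bis(benzyloxy)benzaldehyde | O=Cc1c(O)cc(OCc2ccccc2)cc1OCc1ccccc1 | intermediate
3 | 1-(2,4,6-trihydroxyphenyl)ethan-1-one (2',4',6'-trihydroxyacetophenone) | CC(=O)c1c(O)cc(O)cc1O | starting material
4 | 1-[2-hydroxy-4,6-bis(benzyloxy)phenyl]ethan-1-one | CC(=O)c1c(O)cc(OCc2ccccc2)cc1OCc1ccccc1 | intermediate
5 | 3-bromo-4-hydroxybenzaldehyde | O=Cc1ccc(O)c(Br)c1 | starting material
6 | (2E)-3-(3-bromo-4-hydroxyphenyl)-1-[2-hydroxy-4,6-bis(benzyloxy)phenyl]prop-2-en-1-one | O=C(/C=C/c1ccc(O)c(Br)c1)c1c(O)cc(OCc2ccccc2)cc1OCc1ccccc1 | intermediate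
7 | 5,7-bis(benzyloxy)-2-(3-bromo-4-hydroxyphenyl)-4H-chromen-4-one | O=c1cc(-c2ccc(O)c(Br)c2)oc2cc(OCc3ccccc3)cc(OCc3ccccc3)c12 | intermediate
8 | 4-benzyloxybenzaldehyde | O=Cc1ccc(OCc2ccccc2)cc1 | starting material
9 | 1-(benzyloxy)-4-ethenylbenzene | C=Cc1ccc(OCc2ccccc2)cc1 | intermediate
10 | 5,7-bis(benzyloxy)-2-{3-[(E)-2-(4-benzyloxyphenyl)ethenyl]-4-hydroxyphenyl}-4H-chromen-4-one | O=c1cc(-c2ccc(O)c(/C=C/c3ccc(OCc4ccccc4)cc3)c2)oc2cc(OCc3ccccc3)cc(OCc3ccccc3)c12 | intermediate
11 | benzyl 2-[(E)-2-(4-benzyloxyphenyl)ethenyl]-4-[5,7-bis(benzyloxy)-4-oxo-4H-chromen-2-yl]phenyl carbonate | c1ccccc1COc1ccc(/C=C/c2cc(-c3cc(=O)c4c(OCc5ccccc5)cc(OCc5ccccc5)cc4o3)ccc2OC(=O)OCc2ccccc2)cc1 | intermediate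
12 | 3,5-bis(benzyloxy)-2-(dimethoxymethyl)phenol | COC(OC)c1c(O)cc(OCc2ccccc2)cc1OCc1ccccc1 | intermediate (not isolated)
13 | (6E)-3,5-bis(benzyloxy)-6-(methoxymethylidene)cyclohexa-2,4-dien-1-one (drawn E; it interconverts with the Z form through the oxocarbenium ion) | CO/C=C1/C(=O)C=C(OCc2ccccc2)C=C1OCc1ccccc1 | intermediate (not isolated)
14 | benzyl 2-[(2R,3R,4R)-5,7-bis(benzyloxy)-2-(4-benzyloxyphenyl)-4-methoxy-3,4-dihydro-2H-chromen-3-yl]-4-[5,7-bis(benzyloxy)-4-oxo-4H-chromen-2-yl]phenyl carbonate | CO[C@H]1c2c(OCc3ccccc3)cc(OCc3ccccc3)cc2O[C@@H](c2ccc(OCc3ccccc3)cc2)[C@@H]1c1cc(-c2cc(=O)c3c(OCc4ccccc4)cc(OCc4ccccc4)cc3o2)ccc1OC(=O)OCc1ccccc1 | intermediate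
15 | benzyl 2-[(2R,3R,4R)-5,7-bis(benzyloxy)-2-(4-benzyloxyphenyl)-4-hydroxy-3,4-dihydro-2H-chromen-3-yl]-4-[5,7-bis(benzyloxy)-4-oxo-4H-chromen-2-yl]phenyl carbonate | O[C@H]1c2c(OCc3ccccc3)cc(OCc3ccccc3)cc2O[C@@H](c2ccc(OCc3ccccc3)cc2)[C@@H]1c1cc(-c2cc(=O)c3c(OCc4ccccc4)cc(OCc4ccccc4)cc3o2)ccc1OC(=O)OCc1ccccc1 | intermediate
16 | benzyl 2-[(2R,3S)-5,7-bis(benzyloxy)-2-(4-benzyloxyphenyl)-4-oxo-3,4-dihydro-2H-chromen-3-yl]-4-[5,7-bis(benzyloxy)-4-oxo-4H-chromen-2-yl]phenyl carbonate | O=C1c2c(OCc3ccccc3)cc(OCc3ccccc3)cc2O[C@@H](c2ccc(OCc3ccccc3)cc2)[C@@H]1c1cc(-c2cc(=O)c3c(OCc4ccccc4)cc(OCc4ccccc4)cc3o2)ccc1OC(=O)OCc1ccccc1 | intermediate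
17 | (2R,3S)-3-[5-(5,7-dihydroxy-4-oxo-4H-chromen-2-yl)-2-hydroxyphenyl]-5,7-dihydroxy-2-(4-hydroxyphenyl)-2,3-dihydro-4H-chromen-4-one | O=C1c2c(O)cc(O)cc2O[C@@H](c2ccc(O)cc2)[C@@H]1c1cc(-c2cc(=O)c3c(O)cc(O)cc3o2)ccc1O | target

## Step count and least certain steps

Total step count: 11. Longest linear sequence: 9 steps (steps 2, 3, 4, 6, 7, 8, 9, 10 and 11, from 3 to 17).

Step 8 (key step, proposed new method).
- What may go wrong: the two benzyloxy groups stabilise 13 so strongly that its ion pair with a phosphate is a weak electrophile, and a 1,2-diarylethene is a poorer nucleophile than a styrene. The likely failure is therefore slow cycloaddition, with self-condensation of 13 on the electron-rich ring of 2 or 12 and Friedel-Crafts attack on C6 or C8 of the flavone taking over. The second risk is poor facial selectivity, since the catalyst holds 13 only through one hydrogen bond.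
- Fallback by known reactions, setting out from 4, 7 and 8 and returning at 17: bromoflavone 7 is O-benzylated (BnBr, K2CO3, DMF) to 5,7-bis(benzyloxy)-2-[4-(benzyloxy)-3-bromophenyl]-4H-chromen-4-one F1. Ketone 4 is protected (chloromethyl methyl ether, NaH, DMF) as 1-[2-(methoxymethoxy)-4,6-bis(benzyloxy)phenyl]ethan-1-one F2. Palladium-catalysed alpha-arylation of F2 with F1 (Pd(OAc)2, 2-dicyclohexylphosphino-2',4',6'-triisopropylbiphenyl, K3PO4, toluene, 100 °C) gives the protected deoxybenzoin F3, and HCl in MeOH/THF frees the 2-hydroxydeoxybenzoin F4. Condensation of F4 with aldehyde 8 (piperidine, EtOH, reflux) proceeds by Knoevenagel condensation and oxa-Michael closure, with C3 settling trans, and gives the racemic 2,3-trans hexabenzyl flavanone F5. Preparative HPLC on a polysaccharide chiral stationary phase separates the (2R,3S) enantiomer F6, and hydrogenolysis (H2, Pd/C, THF/MeOH) gives 17. This route is longer and gives up half of the material at the resolution, but every reaction type in it is established.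

Step 9.
- What may go wrong: the C4 cation may lose the C3 proton (E1) to give a 3-aryl-2H-chromene, which erases the C3 stereocentre, and exchange may stay incomplete because the methanol set free competes with water.
- Fallback, setting out from 14 and returning at 16 without passing through 15: oxidation with 2,3-dichloro-5,6-dicyano-1,4-benzoquinone in CH2Cl2/pH 7 buffer at 0 °C → rt. The reagent abstracts the C4 hydride, which is axial and aligned with ring A; water adds to the methoxy oxocarbenium ion and the hemiketal loses methanol to give ketone 16. Loss of the C3 proton on this path would give an enol ether that hydrolyses to the same ketone, with C3 again settling trans.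

Step 3.
- What may go wrong: the phenoxide of 5 makes the aldehyde a vinylogous carboxylate, so the condensation may be slow and incomplete and the materials may degrade on forcing.
- Fallback, setting out from 5 and 4 and returning at 6: 5 is protected (chloromethyl methyl ether, iPr2NEt, CH2Cl2) as 3-bromo-4-(methoxymethoxy)benzaldehyde F7. Claisen-Schmidt condensation of F7 with 4 (KOH, EtOH, rt) gives the protected chalcone F8, and HCl in MeOH/THF removes the acetal to give 6. Any flavanone formed by acid-mediated ring closure at this point is converted to 7 in step 4 as well.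

Step 6.
- What may go wrong: oxidative addition of the aryl bromide may be slow because the ring carries a phenoxide, some arylation may occur at the internal alkene carbon (1,1-diarylethene), and 9 may polymerise on heating.
- Fallback, setting out from 9 and 7 and returning at 10: cross-metathesis of 9 with 2-ethenyl-4,4,5,5-tetramethyl-1,3,2-dioxaborolane (second-generation Grubbs catalyst, CH2Cl2, 40 °C) gives 2-[(E)-2-(4-benzyloxyphenyl)ethenyl]-4,4,5,5-tetramethyl-1,3,2-dioxaborolane F9. Suzuki-Miyaura coupling of F9 with 7 (Pd(PPh3)4, K2CO3, dioxane/H2O, 90 °C) gives 10 with the alkene position and geometry fixed by the boronate.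

Step 11.
- What may go wrong: over-reduction, namely saturation of the flavone C2–C3 double bond or hydrogenolysis of the benzylic C2–O1 bond of the flavanone, and stalling at partly benzylated stages because the intermediates dissolve poorly.
- Fallback, setting out from 16 and returning at 17: Lewis-acid debenzylation with BCl3 and pentamethylbenzene as cation scavenger in CH2Cl2 at −78 °C. It cleaves the benzyl ethers and the benzyl–oxygen bond of the carbonate, whose carbonic half-ester decarboxylates on aqueous work-up, and needs neither hydrogen nor a metal.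

## Further compounds

F1 | step 8 | 5,7-bis(benzyloxy)-2-[4-(benzyloxy)-3-bromophenyl]-4H-chromen-4-one | O=c1cc(-c2ccc(OCc3ccccc3)c(Br)c2)oc2cc(OCc3ccccc3)cc(OCc3ccccc3)c12
F2 | step 8 | 1-[2-(methoxymethoxy)-4,6-bis(benzyloxy)phenyl]ethan-1-one | CC(=O)c1c(OCOC)cc(OCc2ccccc2)cc1OCc1ccccc1
F3 | step 8 | 2-{2-(benzyloxy)-5-[5,7-bis(benzyloxy)-4-oxo-4H-chromen-2-yl]phenyl}-1-[2-(methoxymethoxy)-4,6-bis(benzyloxy)phenyl]ethan-1-one | O=C(Cc1cc(-c2cc(=O)c3c(OCc4ccccc4)cc(OCc4ccccc4)cc3o2)ccc1OCc1ccccc1)c1c(OCOC)cc(OCc2ccccc2)cc1OCc1ccccc1
F4 | step 8 | 2-{2-(benzyloxy)-5-[5,7-bis(benzyloxy)-4-oxo-4H-chromen-2-yl]phenyl}-1-[2-hydroxy-4,6-bis(benzyloxy)phenyl]ethan-1-one | O=C(Cc1cc(-c2cc(=O)c3c(OCc4ccccc4)cc(OCc4ccccc4)cc3o2)ccc1OCc1ccccc1)c1c(O)cc(OCc2ccccc2)cc1OCc1ccccc1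
F5 | step 8 | racemic 2,3-trans-5,7-bis(benzyloxy)-3-{2-(benzyloxy)-5-[5,7-bis(benzyloxy)-4-oxo-4H-chromen-2-yl]phenyl}-2-(4-benzyloxyphenyl)-2,3-dihydro-4H-chromen-4-one (racemate, written without descriptors) | O=C1c2c(OCc3ccccc3)cc(OCc3ccccc3)cc2OC(c2ccc(OCc3ccccc3)cc2)C1c1cc(-c2cc(=O)c3c(OCc4ccccc4)cc(OCc4ccccc4)cc3o2)ccc1OCc1ccccc1
F6 | step 8 | (2R,3S)-5,7-bis(benzyloxy)-3-{2-(benzyloxy)-5-[5,7-bis(benzyloxy)-4-oxo-4H-chromen-2-yl]phenyl}-2-(4-benzyloxyphenyl)-2,3-dihydro-4H-chromen-4-one | O=C1c2c(OCc3ccccc3)cc(OCc3ccccc3)cc2O[C@@H](c2ccc(OCc3ccccc3)cc2)[C@@H]1c1cc(-c2cc(=O)c3c(OCc4ccccc4)cc(OCc4ccccc4)cc3o2)ccc1OCc1ccccc1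
F0 | step 9 | none | none
F7 | step 3 | 3-bromo-4-(methoxymethoxy)benzaldehyde | COCOc1ccc(C=O)cc1Br
F8 | step 3 | (2E)-3-[3-bromo-4-(methoxymethoxy)phenyl]-1-[2-hydroxy-4,6-bis(benzyloxy)phenyl]prop-2-en-1-one | O=C(/C=C/c1ccc(OCOC)c(Br)c1)c1c(O)cc(OCc2ccccc2)cc1OCc1ccccc1
F9 | step 6 | 2-[(E)-2-(4-benzyloxyphenyl)ethenyl]-4,4,5,5-tetramethyl-1,3,2-dioxaborolane | CC1(C)OB(/C=C/c2ccc(OCc3ccccc3)cc2)OC1(C)C
F0 | step 11 | none | none
A1 | alternative 1 | 2-{2-(benzyloxy)-5-[5,7-bis(benzyloxy)-4-oxo-4H-chromen-2-yl]phenyl}-1-[2-hydroxy-4,6-bis(benzyloxy)phenyl]ethan-1-one | O=C(Cc1cc(-c2cc(=O)c3c(OCc4ccccc4)cc(OCc4ccccc4)cc3o2)ccc1OCc1ccccc1)c1c(O)cc(OCc2ccccc2)cc1OCc1ccccc1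
A2 | alternative 1 | 4-(benzyloxy)-3-{2-[2-hydroxy-4,6-bis(benzyloxy)phenyl]-2-oxoethyl}-2H-pyran-2-one | O=C(Cc1c(OCc2ccccc2)ccoc1=O)c1c(O)cc(OCc2ccccc2)cc1OCc1ccccc1
A3 | alternative 1 | 5,7-bis(benzyloxy)-2-ethynyl-4H-chromen-4-one | C#Cc1cc(=O)c2c(OCc3ccccc3)cc(OCc3ccccc3)cc2o1
A4 | alternative 2 | 2-{4-(benzyloxy)-3-[5,7-bis(benzyloxy)-4-oxo-4H-chromen-3-yl]phenyl}-5-hydroxy-7-[(triisopropylsilyl)oxy]-4H-chromen-4-one | O=c1cc(-c2ccc(OCc3ccccc3)c(-c3coc4cc(OCc5ccccc5)cc(OCc5ccccc5)c4c3=O)c2)oc2cc(O[Si](C(C)C)(C(C)C)C(C)C)cc(O)c12
A5 | alternative 2 | 2-{4-(benzyloxy)-3-[5,7-bis(benzyloxy)-4-oxo-4H-chromen-3-yl]phenyl}-6-(2-diazoacetyl)-4H-pyran-4-one | [N-]=[N+]=CC(=O)c1cc(=O)cc(-c2ccc(OCc3ccccc3)c(-c3coc4cc(OCc5ccccc5)cc(OCc5ccccc5)c4c3=O)c2)o1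
A6 | alternative 2 | (ethynyloxy)tri(propan-2-yl)silane | C#CO[Si](C(C)C)(C(C)C)C(C)C
A7 | alternative 3 | (2R,3S)-5,7-bis(benzyloxy)-3-{2-(benzyloxy)-5-[5,7-bis(benzyloxy)-4-oxo-4H-chromen-2-yl]phenyl}-2-(4-benzyloxyphenyl)-2,3-dihydro-4H-chromen-4-one | O=C1c2c(OCc3ccccc3)cc(OCc3ccccc3)cc2O[C@@H](c2ccc(OCc3ccccc3)cc2)[C@@H]1c1cc(-c2cc(=O)c3c(OCc4ccccc4)cc(OCc4ccccc4)cc3o2)ccc1OCc1ccccc1
A8 | alternative 3 | 2-{2-(benzyloxy)-5-[5,7-bis(benzyloxy)-4-oxo-4H-chromen-2-yl]phenyl}-3-(4-benzyloxyphenyl)-1-[2-hydroxy-4,6-bis(benzyloxy)phenyl]prop-2-en-1-one (alkene geometry not fixed) | O=C(C(=Cc1ccc(OCc2ccccc2)cc1)c1cc(-c2cc(=O)c3c(OCc4ccccc4)cc(OCc4ccccc4)cc3o2)ccc1OCc1ccccc1)c1c(O)cc(OCc2ccccc2)cc1OCc1ccccc1
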